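The cycloheptane ring is read as a masked 8-oxabicyclo[3.2.1]octenone (guaiane numbering, defined below). The C1 hydroxyl oxygen, which sits 1,4 to C7–H across the C6 ketone, is taken as the oxygen of a cyclopenta-fused furan, and C8–C9(O)–C10(O) as an oxygenated oxyallyl cation. A (4+3) cycloaddition of the silyloxyallyl cation from silyl enol ether 8 with furan 6 forms C1–C10 and C7–C8 in one operation, closing the seven-membered ring and fixing C1 anti to a C4 silyloxy stereocentre. The methoxy group then serves as a reductive leaving group for exo hydroxylation at C10, the furan alkene becomes the C6 ketone, and SmI2 finally opens the C7–O bridge.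

Key step: step 6

Remark on numbering: guaiane numbering is used for all intermediates. C1 = ring-fusion carbinol carbon, C2/C3 = cyclopentane CH2 groups, C4 = carbon bearing the exocyclic CH2 (C15), C5 = ring-fusion CH, C6 = ketone carbon, C7 = isopropyl-bearing carbon, C8 = CH2, C9 = acyloxy carbon, C10 = C(CH3)OH. β is the face of the seven-membered ring that carries the C1 oxygen, α the opposite face. In the oxygen-bridged intermediates, exo is the side of the oxygen bridge and endo the side of the other bridge.

Assumption: cycloadduct 10 is carried forward as the mixture of C10 epimers, because C10 is planarised and reset in step 7.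

**Step 1**
Reactants: 1 cyclopentane-1,3-dione; 2 1-bromo-3-methylbutan-2-one
Product: 3 2-(3-methyl-2-oxobutyl)cyclopentane-1,3-dione
Conditions: KOH (1 equiv), H2O, rt
Reagents that add atoms: none
Why: Enolate C-alkylation of the cyclic 1,3-dione by the α-bromo ketone in water, where hydrogen bonding to the enolate oxygens favours carbon over oxygen attack; no stereocentre is formed.

**Step 2**
Reactants: 3 2-(3-methyl-2-oxobutyl)cyclopentane-1,3-dione
Product: 4 2-isopropyl-5,6-dihydro-4H-cyclopenta[b]furan-4-one
Conditions: p-TsOH·H2O (cat.), toluene, reflux, Dean–Stark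
Reagents that add atoms: none
Why: Paal–Knorr furan synthesis: acid-catalysed cyclodehydration of the 1,4-diketone unit places the isopropyl group on the furan α-carbon and leaves the second ring ketone at C4.

**Step 3**
Reactants: 4 2-isopropyl-5,6-dihydro-4H-cyclopenta[b]furan-4-one
Product: 5 (S)-2-isopropyl-5,6-dihydro-4H-cyclopenta[b]furan-4-ol
Conditions: (R)-tetrahydro-1-methyl-3,3-diphenyl-1H,3H-pyrrolo[1,2-c][1,3,2]oxazaborole (15 mol %), BH3·SMe2, THF, −20 °C; MeOH quench
Reagents that add atoms: none
Why: Corey–Bakshi–Shibata reduction in which the furan carbon is the large and the ring CH2 the small substituent (as in 1-indanone), so the (R)-catalyst should give the (S)-carbinol that later directs the cycloaddition.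

**Step 4**
Reactants: 5 (S)-2-isopropyl-5,6-dihydro-4H-cyclopenta[b]furan-4-ol
Product: 6 (S)-4-(tert-butyldimethylsilyloxy)-2-isopropyl-5,6-dihydro-4H-cyclopenta[b]furan
Conditions: t-BuMe2SiCl, imidazole, DMF, 0 °C to rt
Reagents that add atoms: tert-butyldimethylsilyl chloride CC(C)(C)[Si](C)(C)Cl
Why: Standard silylation of a secondary alcohol; the bulky silyl ether is the facial control element for step 6 and survives the later base, hydride and electron-transfer steps.

**Step 5**
Reactants: 7 3,3-dimethoxybutan-2-one
Product: 8 3,3-dimethoxy-2-(triethylsilyloxy)but-1-ene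
Conditions: LiN(i-Pr)2, THF, −78 °C; Et3SiCl
Reagents that add atoms: chlorotriethylsilane CC[Si](Cl)(CC)CC
Why: Kinetic enolate formation is possible only at the acetyl methyl group (the other α-carbon is the ketal carbon), and O-silylation gives the silyl enol ether of the α-keto ketal.

**Step 6**
Reactants: 6 (S)-4-(tert-butyldimethylsilyloxy)-2-isopropyl-5,6-dihydro-4H-cyclopenta[b]furan; 8 3,3-dimethoxy-2-(triethylsilyloxy)but-1-ene
Product: 10 4-(tert-butyldimethylsilyloxy)-1,7-epoxy-10-methoxyguai-5-en-9-one (oxygen bridge on the β face; C4 silyloxy group anti to the C8–C10 bridge; both C10 epimers), via silyloxyallyl cation triflate 9 (not isolated)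
Conditions: Me3SiOTf (0.2 equiv), CH2Cl2, −78 °C; aq. NaHCO3
Reagents that add atoms: none
Why: Me3SiOTf ionises one methoxy group of 8 to the 2-silyloxyallyl cation 9, whose oxocarbenium carbon C10 attacks the furan α-carbon C1 and whose enol-silane carbon C8 then closes onto the resulting furan-derived oxocarbenium carbon C7, with loss of the triethylsilyl group giving the C9 ketone. The closest known reaction type is the silyl-triflate-promoted (4+3) cycloaddition of furans with silyl enol ethers of α-keto acetals (alkoxy-substituted silyloxyallyl cations). The cycloheptene ring C1–C5–C6–C7–C8–C9–C10 is closed by intermolecular (4+3) annulation across the furan 2,5-positions, the second bond forming in a 7-(enolendo)-exo-trig attack that also creates the oxygen-bridged bicyclo[3.2.1] frame. C1 and C7 are set together because both bonds form on one furan face, and that face should be the one anti to the C4 silyloxy group on the rigid bicyclic furan, so the C4 centre from step 3 controls the absolute configuration; C10 forms as an epimer mixture that converges in step 7. The step needs head-to-head regioselectivity (C10 to C1, C8 to C7), which the polarity of 9 (electrophilic oxocarbenium terminus, nucleophilic enol-silane terminus) and the furan should secure: C1 is activated by the adjacent ring alkyl substituent and is less encumbered than the isopropyl-bearing C7.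

**Step 7**
Reactants: 10 4-(tert-butyldimethylsilyloxy)-1,7-epoxy-10-methoxyguai-5-en-9-one
Product: 12 4-(tert-butyldimethylsilyloxy)-1,7-epoxy-10β-hydroxyguai-5-en-9-one, via lithium enolate 11 (not isolated)
Conditions: lithium 4,4'-di-tert-butylbiphenylide (2.1 equiv), THF, −78 °C; then trans-2-(phenylsulfonyl)-3-phenyloxaziridine, −78 °C; aq. NH4Cl
Reagents that add atoms: trans-2-(phenylsulfonyl)-3-phenyloxaziridine O=S(=O)(c1ccccc1)N1OC1c1ccccc1
Why: Two-electron reduction of the α-methoxy ketone expels methoxide and gives the C9–C10 lithium enolate regiospecifically from either C10 epimer (the β-disposed C1–O bond is retained at −78 °C), and Davis oxidation of the enolate then occurs on the exo face, syn to the oxygen bridge and away from the C5=C6 bridge, so the C10 hydroxyl becomes axial and cis to the C1 oxygen with the methyl group equatorial.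

**Step 8**
Reactants: 12 4-(tert-butyldimethylsilyloxy)-1,7-epoxy-10β-hydroxyguai-5-en-9-one
Product: 13 4-(tert-butyldimethylsilyloxy)-1,7-epoxyguai-5-ene-9α,10β-diol
Conditions: LiBH(s-Bu)3 (3 equiv), THF, −78 °C; aq. NH4Cl
Reagents that add atoms: none
Why: Ketone reduction by a bulky hydride from the exo face (the endo face of C9 is covered by the C5=C6 bridge), the usual behaviour of 8-oxabicyclo[3.2.1]octan-3-ones, should give the axial C9 alcohol trans to the C10 hydroxyl.

**Step 9**
Reactants: 13 4-(tert-butyldimethylsilyloxy)-1,7-epoxyguai-5-ene-9α,10β-diol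
Product: 14 1,7-epoxyguai-5-ene-4,9α,10β-triol
Conditions: n-Bu4NF, THF, 0 °C to rt
Reagents that add atoms: none
Why: Fluoride cleavage of the silyl ether unmasks the allylic C4 alcohol once its directing role is over.

**Step 10**
Reactants: 14 1,7-epoxyguai-5-ene-4,9α,10β-triol
Product: 15 1,7-epoxy-9α,10β-dihydroxyguai-5-en-4-one
Conditions: MnO2 (activated, excess), CH2Cl2, rt
Reagents that add atoms: none
Why: MnO2 oxidises only the allylic C4 alcohol to the enone; the saturated C9 and tertiary C10 alcohols are inert, the trans-diaxial diol cannot undergo glycol cleavage, and the C4 stereocentre is deliberately destroyed here.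

**Step 11**
Reactants: 15 1,7-epoxy-9α,10β-dihydroxyguai-5-en-4-one
Product: 16 1,7-epoxyguaia-4(15),5-diene-9α,10β-diol
Conditions: Ph3PCH3Br, KOt-Bu (excess), THF, 0 °C to rt
Reagents that add atoms: methyltriphenylphosphonium bromide C[P+](c1ccccc1)(c1ccccc1)c1ccccc1.[Br-]
Why: Wittig methylenation of the enone carbonyl (1,2-addition) installs C15 and gives the exocyclic 1,3-diene; excess ylide compensates for the two free hydroxyl groups.

**Step 12**
Reactants: 16 1,7-epoxyguaia-4(15),5-diene-9α,10β-diol; 17 angelic anhydride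
Product: 18 9α-angeloyloxy-1,7-epoxyguaia-4(15),5-dien-10β-ol
Conditions: LiN(SiMe3)2 (1.1 equiv), THF, −78 to 0 °C; aq. NH4Cl
Reagents that add atoms: none
Why: Acylation of the lithium alkoxide with the anhydride at low temperature, without a nucleophilic amine catalyst, avoids angelate-to-tiglate isomerisation; the secondary C9 alkoxide reacts, while the hindered tertiary C10 hydroxyl, trans-diaxial to it, is neither acylated nor able to receive the acyl group by migration.

**Step 13**
Reactants: 18 9α-angeloyloxy-1,7-epoxyguaia-4(15),5-dien-10β-ol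
Product: 19 9α-angeloyloxy-1,7:5,6-diepoxyguai-4(15)-en-10β-ol (5,6-epoxide on the exo face)
Conditions: dimethyldioxirane (1.1 equiv, acetone), CH2Cl2, −40 °C
Reagents that add atoms: dimethyldioxirane CC1(C)OO1
Why: Electrophilic epoxidation (Prilezhaev type, neutral dioxirane) should take the more substituted, more electron-rich C5=C6 bond of the diene on the exo face, because the endo face is covered by the axial C9 ester, while the exocyclic methylidene and the electron-poor angelate alkene remain.

**Step 14**
Reactants: 19 9α-angeloyloxy-1,7:5,6-diepoxyguai-4(15)-en-10β-ol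
Product: 20 9α-angeloyloxy-1,7-epoxy-10β-hydroxy-5αH-guai-4(15)-en-6-one
Conditions: Pd(PPh3)4 (5 mol %), THF, 0 °C to rt
Reagents that add atoms: none
Why: Zerovalent-palladium-catalysed isomerisation of a 1,3-diene monoepoxide to a β,γ-unsaturated ketone (as in cyclopentadiene monoepoxide to cyclopent-3-enone): ionisation of the allylic C5–O bond gives a π-allyl alkoxide whose only β-hydrogen is C6–H, and return of that hydrogen to C5 on the endo face gives the C6 ketone with C5–H anti to the oxygen bridge, the only strain-free fusion of the cyclopentane.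

**Step 15**
Reactants: 20 9α-angeloyloxy-1,7-epoxy-10β-hydroxy-5αH-guai-4(15)-en-6-one
Product: 21 CNP0124926.1 (9α-angeloyloxy-1β,10β-dihydroxy-5αH,7βH-guai-4(15)-en-6-one)
Conditions: SmI2 (2.5 equiv), THF–MeOH, −78 °C; pH 7 buffer
Reagents that add atoms: none
Why: SmI2 reduction of an α-alkoxy ketone: the C6 ketyl expels the α-oxygen at C7, which releases the C1 tertiary alkoxide, and the samarium enolate should be protonated at C7 on the face just vacated by the oxygen (proton relayed from methanol held at the neighbouring C1–O–Sm), giving C7–H cis to the C1 hydroxyl; the enoate and the β,γ-alkene are not reduced at −78 °C.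

**Compound list**

1 | cyclopentane-1,3-dione | O=C1CCC(=O)C1 | starting material
2 | 1-bromo-3-methylbutan-2-one | CC(C)C(=O)CBr | starting material
3 | 2-(3-methyl-2-oxobutyl)cyclopentane-1,3-dione | CC(C)C(=O)CC1C(=O)CCC1=O | intermediate
4 | 2-isopropyl-5,6-dihydro-4H-cyclopenta[b]furan-4-one | CC(C)c1cc2C(=O)CCc2o1 | intermediate
5 | (S)-2-isopropyl-5,6-dihydro-4H-cyclopenta[b]furan-4-ol | CC(C)c1cc2[C@@H](O)CCc2o1 | intermediate
6 | (S)-4-(tert-butyldimethylsilyloxy)-2-isopropyl-5,6-dihydro-4H-cyclopenta[b]furan | CC(C)c1cc2[C@@H](O[Si](C)(C)C(C)(C)C)CCc2o1 | intermediate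
7 | 3,3-dimethoxybutan-2-one | CC(=O)C(C)(OC)OC | starting material
8 | 3,3-dimethoxy-2-(triethylsilyloxy)but-1-ene | C=C(O[Si](CC)(CC)CC)C(C)(OC)OC | intermediate
9 | 1-methoxy-1-methyl-2-(triethylsilyloxy)allyl cation triflate (not isolated) | C=C(O[Si](CC)(CC)CC)C(C)=[O+]C.[O-]S(=O)(=O)C(F)(F)F | intermediate
10 | 4-(tert-butyldimethylsilyloxy)-1,7-epoxy-10-methoxyguai-5-en-9-one, C10 epimers | CC(C)[C@]12CC(=O)C(C)(OC)[C@@]3(O1)CC[C@H](O[Si](C)(C)C(C)(C)C)C3=C2 | intermediate
11 | lithium C9–C10 enolate of the bridged ketone (not isolated) | CC(C)[C@]12CC([O-])=C(C)[C@@]3(O1)CC[C@H](O[Si](C)(C)C(C)(C)C)C3=C2.[Li+] | intermediate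
12 | 4-(tert-butyldimethylsilyloxy)-1,7-epoxy-10β-hydroxyguai-5-en-9-one | CC(C)[C@]12CC(=O)[C@](C)(O)[C@@]3(O1)CC[C@H](O[Si](C)(C)C(C)(C)C)C3=C2 | intermediate
13 | 4-(tert-butyldimethylsilyloxy)-1,7-epoxyguai-5-ene-9α,10β-diol | CC(C)[C@]12C[C@@H](O)[C@](C)(O)[C@@]3(O1)CC[C@H](O[Si](C)(C)C(C)(C)C)C3=C2 | intermediate
14 | 1,7-epoxyguai-5-ene-4,9α,10β-triol | CC(C)[C@]12C[C@@H](O)[C@](C)(O)[C@@]3(O1)CC[C@H](O)C3=C2 | intermediate
15 | 1,7-epoxy-9α,10β-dihydroxyguai-5-en-4-one | CC(C)[C@]12C[C@@H](O)[C@](C)(O)[C@@]3(O1)CCC(=O)C3=C2 | intermediate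
16 | 1,7-epoxyguaia-4(15),5-diene-9α,10β-diol | CC(C)[C@]12C[C@@H](O)[C@](C)(O)[C@@]3(O1)CCC(=C)C3=C2 | intermediate
17 | angelic anhydride, (Z)-2-methylbut-2-enoic anhydride | C/C=C(/C)C(=O)OC(=O)/C(C)=C\C | starting material
18 | 9α-angeloyloxy-1,7-epoxyguaia-4(15),5-dien-10β-ol | CC(C)[C@]12C[C@@H](OC(=O)/C(C)=C\C)[C@](C)(O)[C@@]3(O1)CCC(=C)C3=C2 | intermediate
19 | 9α-angeloyloxy-1,7:5,6-diepoxyguai-4(15)-en-10β-ol, exo 5,6-epoxide | CC(C)[C@]12C[C@@H](OC(=O)/C(C)=C\C)[C@](C)(O)[C@@]3(O1)CCC(=C)[C@]35O[C@H]25 | intermediate
20 | 9α-angeloyloxy-1,7-epoxy-10β-hydroxy-5αH-guai-4(15)-en-6-one | C=C1CC[C@@]2(O3)[C@H]1C(=O)[C@@]3(C(C)C)C[C@@H](OC(=O)/C(C)=C\C)[C@]2(C)O | intermediate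
21 | CNP0124926.1 | C=C1CC[C@@]2(O)[C@H]1C(=O)[C@@H](C(C)C)C[C@@H](OC(=O)/C(C)=C\C)[C@]2(C)O | target

Total step count: 15. Longest linear sequence: 14 steps (steps 1–4 and 6–15); step 5 is a one-step side branch.

**Steps most likely to fail**

Step 6. The silyl triflate may ionise the furylcarbinyl silyl ether or drive Friedel–Crafts attack at the free furan β-position instead of cycloaddition. Forming the vicinal fully substituted C1–C10 bond may also erode regio- or facial selectivity. The fallback sets out from 6 and generates the oxyallyl cation without a Lewis acid, from 3,3-dichlorobutan-2-one with Et3N in CF3CH2OH at rt. This should give the chloro ketone cycloadduct F1 with the same polarity-controlled regiochemistry. Two-electron reduction of F1 with lithium 4,4'-di-tert-butylbiphenylide expels chloride and gives the same lithium enolate 11, which is hydroxylated as in step 7, so the fallback comes back to the route at 12.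

Step 7. The enolate may lose the bridging oxygen by β-elimination (ring opening to a cycloheptenone), the ketone may be over-reduced, or oxygen transfer to the hindered tetrasubstituted enolate may be slow. The fallback sets out from 10 and separates the operations. SmI2 in THF–MeOH at −78 °C removes the methoxy group to give the methyl ketone F2. Thermodynamic soft enolisation with Me3SiI and HN(SiMe3)2 gives the more substituted trimethylsilyl enol ether F3. Rubottom oxidation of F3 (dimethyldioxirane, 1 equiv, −78 °C, then mild acid) on the exo face returns to the route at 12.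

Step 14. Zerovalent palladium may fail to ionise the hindered vinyl epoxide on the endo face, or the hydrogen may be returned to C15 to give the conjugated enone. The fallback sets out from 15 and bypasses the diene and the epoxide (steps 11–14).
- Acylation as in step 12 gives the enone angelate F4.
- Copper-catalysed conjugate borylation (CuCl, NaOt-Bu, 1,2-bis(diphenylphosphino)benzene, bis(pinacolato)diboron, MeOH, THF) places boron on C6 from the exo face and protonates C5 to the strain-free fusion, giving the boryl ketone F5.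
- Takai–Lombardo methylenation (Zn, CH2Br2, TiCl4) of the C4 ketone gives the methylidene boronate F6.
- NaBO3·4H2O oxidation of the C–B bond gives the C6 alcohol F7.
- Dess–Martin oxidation returns to the route at 20.

**Further compounds**

F1 | step 6 | 4-(tert-butyldimethylsilyloxy)-10-chloro-1,7-epoxyguai-5-en-9-one, C10 epimers | CC(C)[C@]12CC(=O)C(C)(Cl)[C@@]3(O1)CC[C@H](O[Si](C)(C)C(C)(C)C)C3=C2
F2 | step 7 | 4-(tert-butyldimethylsilyloxy)-1,7-epoxyguai-5-en-9-one, C10 epimers | CC(C)[C@]12CC(=O)C(C)[C@@]3(O1)CC[C@H](O[Si](C)(C)C(C)(C)C)C3=C2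
F3 | step 7 | 4-(tert-butyldimethylsilyloxy)-1,7-epoxy-9-(trimethylsilyloxy)guaia-5,9-diene | CC(C)[C@]12CC(O[Si](C)(C)C)=C(C)[C@@]3(O1)CC[C@H](O[Si](C)(C)C(C)(C)C)C3=C2
F4 | step 14 | 9α-angeloyloxy-1,7-epoxy-10β-hydroxyguai-5-en-4-one | CC(C)[C@]12C[C@@H](OC(=O)/C(C)=C\C)[C@](C)(O)[C@@]3(O1)CCC(=O)C3=C2
F5 | step 14 | 9α-angeloyloxy-1,7-epoxy-10β-hydroxy-6-(pinacolatoboryl)-5αH-guaian-4-one, boron exo | O=C1CC[C@@]2(O3)[C@H]1[C@H](B4OC(C)(C)C(C)(C)O4)[C@@]3(C(C)C)C[C@@H](OC(=O)/C(C)=C\C)[C@]2(C)O
F6 | step 14 | 9α-angeloyloxy-1,7-epoxy-6-(pinacolatoboryl)-5αH-guai-4(15)-en-10β-ol | C=C1CC[C@@]2(O3)[C@H]1[C@H](B4OC(C)(C)C(C)(C)O4)[C@@]3(C(C)C)C[C@@H](OC(=O)/C(C)=C\C)[C@]2(C)O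
F7 | step 14 | 9α-angeloyloxy-1,7-epoxy-5αH-guai-4(15)-ene-6,10β-diol, C6 hydroxyl exo | C=C1CC[C@@]2(O3)[C@H]1[C@H](O)[C@@]3(C(C)C)C[C@@H](OC(=O)/C(C)=C\C)[C@]2(C)O
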